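**Strategy.** The hexaprenyl chain is cut between C5′, the homoallylic CH2 of the first prenyl unit (chain numbered from the benzylic carbon C1′), and C6′, the vinylic CH of the C6′=C7′ olefin. A nickel-electrocatalytic decarboxylative alkenylation forms this sp3–sp2 bond in one operation: the N-hydroxyphthalimide ester of an (E)-6-aryl-4-methylhex-4-enoic acid releases the C5′ radical, which is joined to a geranylgeraniol-derived C24 (E)-alkenyl iodide with retention of geometry. The step exploits the repeating CH2–CH=C(CH3) motif of the skipped polyene and the cathodic inertness of the hexasubstituted benzene ring when masked as its tetramethyl ether. Oxidative demethylation and dithionite reduction then give the hydroquinone.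

Key step: step 7

Remark on the chemistry: ubiquinol-6 has no stereocentre, so "single enantiomer" is read as the single all-E olefin isomer shown. Chain carbons are numbered C1′ (benzylic CH2) to C24′.

**Step 1**
Reactants: 1 (2E,6E,10E)-geranylgeraniol
Product: 2 (2E,6E,10E)-geranylgeranyl bromide
Conditions: PBr3 (0.4 equiv), Et2O, −10 → 0 °C; used crude
Reagents that add atoms: phosphorus tribromide, BrP(Br)Br
Why: Bromination of a primary allylic alcohol with PBr3 (SN2 displacement of the phosphite ester) at low temperature should proceed without allylic transposition or E/Z scrambling of the C2=C3 olefin.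

**Step 2**
Reactants: 2 (2E,6E,10E)-geranylgeranyl bromide
Product: 4 (5E,9E,13E)-6,10,14,18-tetramethylnonadeca-5,9,13,17-tetraen-1-yne, via trimethylsilyl enyne 3 (not isolated)
Conditions: 1-(trimethylsilyl)propyne, n-BuLi, THF, −78 °C → rt; then MeOH, K2CO3, rt (same flask)
Reagents that add atoms: 1-(trimethylsilyl)propyne, CC#C[Si](C)(C)C
Why: Propargylic lithiation of the silyl-capped propyne and SN2 alkylation of the primary allylic bromide (the silyl cap suppresses allenyl products), followed by base-mediated methanolysis of the C–Si bond, should deliver the 1,5-enyne with all olefin geometries untouched.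

**Step 3**
Reactants: 4 (5E,9E,13E)-6,10,14,18-tetramethylnonadeca-5,9,13,17-tetraen-1-yne
Product: 6 (1E,5E,9E,13E)-1-iodo-2,6,10,14,18-pentamethylnonadeca-1,5,9,13,17-pentaene, via (E)-alkenyldimethylalane 5 (not isolated)
Conditions: AlMe3 (2.5 equiv), Cp2ZrCl2 (0.25 equiv), CH2Cl2, 0 °C → rt; then I2, THF, −30 → 0 °C
Reagents that add atoms: trimethylaluminium, C[Al](C)C; iodine, II
Why: Negishi carboalumination (zirconium-catalysed methylalumination) adds Me–Al syn across the terminal alkyne with aluminium at the terminal carbon, and iodinolysis with retention should give the (E)-2-methyl-1-iodoalkene while the remote trisubstituted olefins stay inert.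

**Step 4**
Reactants: 7 ethyl levulinate
Product: 9 rac-5-methyl-5-vinyldihydrofuran-2(3H)-one, via bromomagnesium alkoxide 8 (not isolated)
Conditions: CH2=CHMgBr (1.05 equiv), THF, −78 → 0 °C; aqueous work-up
Reagents that add atoms: vinylmagnesium bromide, C=C[Mg]Br
Why: Chemoselective Grignard addition to the ketone of the keto ester at low temperature, then 5-exo-trig lactonisation of the tertiary alkoxide with loss of ethoxide; the stereocentre is formed as a racemate and is destroyed in step 5.

**Step 5**
Reactants: 10 2,3,4,5-tetramethoxytoluene; 9 rac-5-methyl-5-vinyldihydrofuran-2(3H)-one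
Product: 13 (E)-4-methyl-6-(2,3,4,5-tetramethoxy-6-methylphenyl)hex-4-enoic acid, via aryllithium 11 (not isolated), via arylmagnesium bromide 12 (not isolated)
Conditions: n-BuLi, TMEDA, THF, 0 °C; MgBr2·OEt2, 0 °C; then 9, CuBr·SMe2 (10 mol%), THF–Me2S, −30 → 0 °C; 1 M HCl work-up
Reagents that add atoms: none
Why: Directed ortho-lithiation at the only ring C–H, transmetalation to magnesium and copper-catalysed anti-SN2′ substitution of the vinyl lactone (allylic carboxylate as leaving group) put the aryl group on the vinyl terminus and release the acid in one operation; the new C2′=C3′ olefin should form mainly as the E isomer (ring CH2 turned away from the incoming CH2Ar in the reactive conformer, as in SN2′ openings of isoprene monoxide), and any Z isomer would be removed by crystallisation of 13 or 14.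

**Step 6**
Reactants: 13 (E)-4-methyl-6-(2,3,4,5-tetramethoxy-6-methylphenyl)hex-4-enoic acid
Product: 14 1,3-dioxoisoindolin-2-yl (E)-4-methyl-6-(2,3,4,5-tetramethoxy-6-methylphenyl)hex-4-enoate
Conditions: N-hydroxyphthalimide, DIC, DMAP (cat.), CH2Cl2, rt
Reagents that add atoms: N-hydroxyphthalimide, O=C1c2ccccc2C(=O)N1O
Why: Carbodiimide (Steglich-type) esterification with N-hydroxyphthalimide gives the redox-active ester under neutral conditions that leave the olefin and the aryl ethers untouched.

**Step 7**
Reactants: 14 redox-active ester (1.5 equiv); 6 (E)-alkenyl iodide (1.0 equiv)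
Product: 15 1-[(2E,6E,10E,14E,18E)-3,7,11,15,19,23-hexamethyltetracosa-2,6,10,14,18,22-hexaen-1-yl]-2,3,4,5-tetramethoxy-6-methylbenzene
Conditions: NiCl2·6H2O (10 mol%), 2,2′-bipyridine (10 mol%), AgNO3 (0.3 equiv), LiCl, DMF, (+)Mg/(−)RVC, undivided cell, constant current, rt
Reagents that add atoms: none
Why: Cathodic reduction generates low-valent (bpy)Ni, which adds oxidatively to the C(sp2)–I bond of 6, while single-electron reduction of 14 (by Ni(I) or at the silver-nanoparticle-coated cathode formed in situ from AgNO3) fragments it to phthalimide anion, CO2 and the primary C5′ radical; radical capture at alkenyl-Ni(II) and reductive elimination from Ni(III) form the C5′–C6′ bond. The closest known reaction type is the Ni-electrocatalytic decarboxylative alkenylation of N-hydroxyphthalimide esters with alkenyl iodides on silver-modified cathodes, a reductive cross-electrophile coupling that has been applied to skipped-polyene (terpenoid) chains of this CH2–CH2–C(CH3)=CH type. No ring is closed and no stereocentre is created; the stereo-element at stake is the E geometry of C6′=C7′, which is fixed in step 3 and should be carried through because oxidative addition and reductive elimination at the alkenyl carbon are stereoretentive. The step needs cross- over homo-coupling, which the orthogonal activation of the two electrophiles (two-electron for the alkenyl iodide, one-electron for the ester) and an excess of the cheaper partner 14 should secure. It also needs the C5′ radical to be trapped before it rearranges: it is a 3-butenyl radical whose only cyclisation (3-exo onto C3′) is slow, reversible and constitutionally degenerate, and no 5-exo or 6-exo acceptor is within reach. The aryl methyl ethers, the benzylic/allylic C1′ position and the five remote trisubstituted olefins should be inert at the mild cathode potential that the sacrificial Mg anode allows.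

**Step 8**
Reactants: 15 hexaprenyl tetramethoxytoluene
Product: 16 ubiquinone-6 (2,3-dimethoxy-5-methyl-6-[(all-E)-hexaprenyl]-1,4-benzoquinone)
Conditions: (NH4)2Ce(NO3)6 (2.5 equiv), MeCN–CH2Cl2–H2O, 0 °C
Reagents that add atoms: water, O
Why: Cerium(IV) oxidative demethylation of the only para-related OMe pair (radical cation, attack of water, loss of methanol) should give the p-quinone, because the tetraalkoxyarene is oxidised at a lower potential than the trisubstituted olefins.

**Step 9**
Reactants: 16 ubiquinone-6
Product: 17 ubiquinol-6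
Conditions: Na2S2O4 (excess), degassed Et2O–H2O, rt, Ar; handled and stored under argon
Reagents that add atoms: none
Why: Two-electron, two-proton reduction of the quinone by dithionite gives the hydroquinone without touching the olefins or the methyl ethers.

**Compound list**

1 | (2E,6E,10E)-3,7,11,15-tetramethylhexadeca-2,6,10,14-tetraen-1-ol (geranylgeraniol) | OC/C=C(\C)CC/C=C(\C)CC/C=C(\C)CCC=C(C)C | starting material
2 | (2E,6E,10E)-1-bromo-3,7,11,15-tetramethylhexadeca-2,6,10,14-tetraene (geranylgeranyl bromide) | BrC/C=C(\C)CC/C=C(\C)CC/C=C(\C)CCC=C(C)C | intermediate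
3 | trimethyl[(5E,9E,13E)-6,10,14,18-tetramethylnonadeca-5,9,13,17-tetraen-1-yn-1-yl]silane | C[Si](C)(C)C#CCC/C=C(\C)CC/C=C(\C)CC/C=C(\C)CCC=C(C)C | intermediate
4 | (5E,9E,13E)-6,10,14,18-tetramethylnonadeca-5,9,13,17-tetraen-1-yne | C#CCC/C=C(\C)CC/C=C(\C)CC/C=C(\C)CCC=C(C)C | intermediate
5 | dimethyl[(1E,5E,9E,13E)-2,6,10,14,18-pentamethylnonadeca-1,5,9,13,17-pentaen-1-yl]alane | C[Al](C)/C=C(\C)CC/C=C(\C)CC/C=C(\C)CC/C=C(\C)CCC=C(C)C | intermediate
6 | (1E,5E,9E,13E)-1-iodo-2,6,10,14,18-pentamethylnonadeca-1,5,9,13,17-pentaene | I/C=C(\C)CC/C=C(\C)CC/C=C(\C)CC/C=C(\C)CCC=C(C)C | intermediate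
7 | ethyl levulinate (ethyl 4-oxopentanoate) | CCOC(=O)CCC(C)=O | starting material
8 | bromomagnesium alkoxide of ethyl 4-hydroxy-4-methylhex-5-enoate (racemic) | CCOC(=O)CCC(C)(O[Mg]Br)C=C | intermediate
9 | rac-5-methyl-5-vinyldihydrofuran-2(3H)-one | C=CC1(C)CCC(=O)O1 | intermediate
10 | 2,3,4,5-tetramethoxytoluene (1,2,3,4-tetramethoxy-5-methylbenzene) | Cc1cc(OC)c(OC)c(OC)c1OC | starting material
11 | (2,3,4,5-tetramethoxy-6-methylphenyl)lithium | [Li]c1c(C)c(OC)c(OC)c(OC)c1OC | intermediate
12 | (2,3,4,5-tetramethoxy-6-methylphenyl)magnesium bromide | Br[Mg]c1c(C)c(OC)c(OC)c(OC)c1OC | intermediate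
13 | (E)-4-methyl-6-(2,3,4,5-tetramethoxy-6-methylphenyl)hex-4-enoic acid | COc1c(OC)c(C)c(C/C=C(\C)CCC(=O)O)c(OC)c1OC | intermediate
14 | 1,3-dioxoisoindolin-2-yl (E)-4-methyl-6-(2,3,4,5-tetramethoxy-6-methylphenyl)hex-4-enoate | COc1c(OC)c(C)c(C/C=C(\C)CCC(=O)ON2C(=O)c3ccccc3C2=O)c(OC)c1OC | intermediate
15 | 1-[(2E,6E,10E,14E,18E)-3,7,11,15,19,23-hexamethyltetracosa-2,6,10,14,18,22-hexaen-1-yl]-2,3,4,5-tetramethoxy-6-methylbenzene | COc1c(OC)c(C)c(C/C=C(\C)CC/C=C(\C)CC/C=C(\C)CC/C=C(\C)CC/C=C(\C)CCC=C(C)C)c(OC)c1OC | intermediate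
16 | ubiquinone-6 | COC1=C(OC)C(=O)C(C/C=C(\C)CC/C=C(\C)CC/C=C(\C)CC/C=C(\C)CC/C=C(\C)CCC=C(C)C)=C(C)C1=O | intermediate
17 | ubiquinol-6 | COc1c(O)c(C)c(C/C=C(\C)CC/C=C(\C)CC/C=C(\C)CC/C=C(\C)CC/C=C(\C)CCC=C(C)C)c(O)c1OC | target

**Total step count:** 9
**Longest linear sequence:** 6 steps (4 → 5 → 6 → 7 → 8 → 9; the branch 1 → 2 → 3 → 7 → 8 → 9 is equally long)

**Steps most likely to fail**

Step 7. The alkyl radical may be reduced or dimerise faster than alkenylnickel captures it, or the alkenyl iodide may be hydrodeiodinated at the cathode, so that cross-coupling stays low. The fallback sets out from 6 and 14 and returns at 15. Compound 6 is converted by iodine–lithium exchange (t-BuLi, Et2O, −78 °C) and ZnCl2 into the alkenylzinc chloride F1. F1 is then coupled with 14 under Ni(acac)2/2,2′-bipyridine catalysis in THF–DMF at rt (decarboxylative Negishi-type alkenylation of a redox-active ester). The same C5′–C6′ bond is formed, but from a preformed organometallic partner and not from two electrophiles under reduction.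

Step 5. E/Z control in the SN2′ opening may be poor, or the aryl Grignard may add to the lactone carbonyl. The fallback sets out from 10 and returns at 13. Compound 10 is lithiated as in step 5, transmetalated with CuBr·SMe2 and allylated with commercial geranyl bromide, so that the E olefin is imported, giving the geranyl arene F2. Terminal-selective bromohydrin formation (NBS, THF–H2O, 0 °C) gives the bromohydrin F3, and K2CO3 in MeOH closes it to the terminal epoxide F4. Periodic acid cleaves F4 to the aldehyde F5, and Pinnick oxidation (NaClO2, NaH2PO4, 2-methyl-2-butene, t-BuOH–H2O) gives 13.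

Step 8. The six olefins may be over-oxidised, or ortho-quinone may form, during cerium(IV) demethylation of the lipophilic substrate. The fallback sets out from 13 and returns at 17. The oxidative demethylation is moved forward to the acid 13 (CAN, MeCN–H2O, 0 °C), giving the quinone acid F6. Reductive acetylation (Zn, Ac2O, pyridine; aqueous work-up) gives the hydroquinone diacetate acid F7, and DIC with N-hydroxyphthalimide (no DMAP) gives its redox-active ester F8. The electrochemical coupling of step 7 with 6 then gives ubiquinol-6 diacetate F9. K2CO3 in degassed MeOH–THF under argon cleaves both acetates to give 17 directly, so the polyene never meets an oxidant.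

**Further compounds**

F1 | step 7 | chloro[(1E,5E,9E,13E)-2,6,10,14,18-pentamethylnonadeca-1,5,9,13,17-pentaen-1-yl]zinc | Cl[Zn]/C=C(\C)CC/C=C(\C)CC/C=C(\C)CC/C=C(\C)CCC=C(C)C
F2 | step 5 | 1-[(2E)-3,7-dimethylocta-2,6-dien-1-yl]-2,3,4,5-tetramethoxy-6-methylbenzene | COc1c(OC)c(C)c(C/C=C(\C)CCC=C(C)C)c(OC)c1OC
F3 | step 5 | (E)-3-bromo-2,6-dimethyl-8-(2,3,4,5-tetramethoxy-6-methylphenyl)oct-6-en-2-ol (racemic) | COc1c(OC)c(C)c(C/C=C(\C)CCC(Br)C(C)(C)O)c(OC)c1OC
F4 | step 5 | 2,2-dimethyl-3-[(E)-3-methyl-5-(2,3,4,5-tetramethoxy-6-methylphenyl)pent-3-en-1-yl]oxirane (racemic) | COc1c(OC)c(C)c(C/C=C(\C)CCC2OC2(C)C)c(OC)c1OC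
F5 | step 5 | (E)-4-methyl-6-(2,3,4,5-tetramethoxy-6-methylphenyl)hex-4-enal | COc1c(OC)c(C)c(C/C=C(\C)CCC=O)c(OC)c1OC
F6 | step 8 | (E)-6-(4,5-dimethoxy-2-methyl-3,6-dioxocyclohexa-1,4-dien-1-yl)-4-methylhex-4-enoic acid | COC1=C(OC)C(=O)C(C/C=C(\C)CCC(=O)O)=C(C)C1=O
F7 | step 8 | (E)-6-(2,5-diacetoxy-3,4-dimethoxy-6-methylphenyl)-4-methylhex-4-enoic acid | COc1c(OC(C)=O)c(C)c(C/C=C(\C)CCC(=O)O)c(OC(C)=O)c1OC
F8 | step 8 | 1,3-dioxoisoindolin-2-yl (E)-6-(2,5-diacetoxy-3,4-dimethoxy-6-methylphenyl)-4-methylhex-4-enoate | COc1c(OC(C)=O)c(C)c(C/C=C(\C)CCC(=O)ON2C(=O)c3ccccc3C2=O)c(OC(C)=O)c1OC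
F9 | step 8 | ubiquinol-6 diacetate | COc1c(OC(C)=O)c(C)c(C/C=C(\C)CC/C=C(\C)CC/C=C(\C)CC/C=C(\C)CC/C=C(\C)CCC=C(C)C)c(OC(C)=O)c1OC
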